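**Assumption:** the target has no stereocentre and is achiral, so there is no enantiomer to select; the route only has to control regiochemistry.

## Retrosynthetic overview

1. No ring is built and there is no C–C bond outside the two benzene rings. The one strategic bond is the diaryl ether C–O bond, and all four bromines are bought in place.
2. Ring A acceptor: 2,4-dibromoanisole 1 is converted (through aryl iodide 2 and λ3-iodane 3) into the symmetric diaryliodonium triflate 4. The normally nucleophilic anisole ortho carbon thereby becomes an aryl cation equivalent.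
3. Ring B donor: 2,5-dibromoanisole 5 is hydroxylated between OMe and Br (aryllithium 6, borate 7) to 3,6-dibromo-2-methoxyphenol 8.
4. Key step: phenoxide 9 (from 8) and 4 combine through aryloxy-λ3-iodane 10 to the dimethyl ether 11. Two centres that are both naturally nucleophilic (phenol oxygen, anisole ortho carbon) are joined.
5. Double O-demethylation of 11 (through boron ester 12) gives the target 13.

## Route

**Step 1**
Reactants: 1 2,4-dibromoanisole (2,4-dibromo-1-methoxybenzene; two molecules per iodine atom)
Product: 4 bis(3,5-dibromo-2-methoxyphenyl)iodonium trifluoromethanesulfonate, via aryl iodide 2 (not isolated), via hydroxy-λ3-iodane 3 (not isolated)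
Conditions: 1 (4.2 equiv), I2 (1.0 equiv), mCPBA (3.1 equiv), TfOH (5 equiv), CH2Cl2, 0 °C to rt, 16 h; Et2O trituration
Reagents that add atoms: iodine ([I][I]); trifluoromethanesulfonic acid (OS(=O)(=O)C(F)(F)F)
Why: One-pot oxidative diaryliodonium synthesis (double SEAr at iodine): the electrophilic iodine species iodinates 1 at C6, the only position activated by OMe and not blocked by bromine, to give 2, which is oxidised in situ to the trivalent-iodine species 3 and attacks a second molecule of 1 at the same position, so the symmetric salt 4 forms with no regiochemical or ligand-selectivity question and no stereocentre.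

**Step 2**
Reactants: 5 2,5-dibromoanisole (1,4-dibromo-2-methoxybenzene)
Product: 8 3,6-dibromo-2-methoxyphenol, via aryllithium 6 (not isolated), via aryl triisopropoxyborate 7 (not isolated)
Conditions: B(Oi-Pr)3 (1.3 equiv), THF, −78 °C; LiN(i-Pr)2 (1.15 equiv, commercial solution) added slowly, −78 °C, 1 h, then to 0 °C; AcOH, 30% H2O2, 0 °C to rt
Reagents that add atoms: hydrogen peroxide (OO)
Why: Directed ortho-metalation with in situ borate trapping followed by oxidative hydroxydeboronation: H6 of 5, flanked by OMe and Br, is by far the most acidic ring proton, the aryllithium 6 is intercepted by the borate at −78 °C before it can lose LiBr or undergo halogen dance, and the C–B bond of 7 is converted to C–OH at the same carbon; no stereocentre is formed.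

**Step 3 (key step)**
Reactants: 8 3,6-dibromo-2-methoxyphenol; 4 bis(3,5-dibromo-2-methoxyphenyl)iodonium trifluoromethanesulfonate
Product: 11 1,4-dibromo-2-(3,5-dibromo-2-methoxyphenoxy)-3-methoxybenzene, via potassium phenoxide 9 (not isolated), via aryloxy-λ3-iodane 10 (not isolated)
Conditions: KOt-Bu (0.98 equiv), THF, 0 °C, 15 min; then 4 (1.15 equiv), THF, rt to 40 °C, 4–12 h
Reagents that add atoms: none
Why: Metal-free O-arylation of a phenoxide with a diaryliodonium salt (ligand exchange at iodine to the T-shaped λ3-iodane 10, then ipso ligand coupling): the anisole ortho carbon reacts as an aryl cation equivalent with the phenoxide oxygen, both aryl ligands are identical so either one transfers the right group, this reaction type tolerates ortho,ortho'-disubstituted phenols and aryl bromides, and the absence of excess base suppresses the aryne pathway; no stereocentre is formed.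

**Step 4**
Reactants: 11 1,4-dibromo-2-(3,5-dibromo-2-methoxyphenoxy)-3-methoxybenzene
Product: 13 3,6-dibromo-2-(3,5-dibromo-2-hydroxyphenoxy)phenol, via bis(dibromoboryl) ester 12 (not isolated)
Conditions: BBr3 (5 equiv), CH2Cl2, −78 °C to rt, 12 h; H2O quench, 0 °C
Reagents that add atoms: none
Why: Lewis-acid ether cleavage with BBr3 (bromide attacks the O-methyl carbon of each ArO(Me)–BBr3 adduct in an SN2 step) removes both methyl groups, leaves the diaryl ether and the four C–Br bonds untouched, and hydrolysis of 12 on quench frees both phenols; no stereocentre is formed.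

## Compound list

1 | 2,4-dibromoanisole (2,4-dibromo-1-methoxybenzene) | COc1ccc(Br)cc1Br | starting material
2 | 1,5-dibromo-3-iodo-2-methoxybenzene (2,4-dibromo-6-iodoanisole) | COc1c(Br)cc(Br)cc1I | intermediate
3 | (3,5-dibromo-2-methoxyphenyl)(hydroxy)(trifluoromethanesulfonyloxy)-λ3-iodane | COc1c(Br)cc(Br)cc1I(O)OS(=O)(=O)C(F)(F)F | intermediate
4 | bis(3,5-dibromo-2-methoxyphenyl)iodonium trifluoromethanesulfonate | COc1c(Br)cc(Br)cc1[I+]c1cc(Br)cc(Br)c1OC.[O-]S(=O)(=O)C(F)(F)F | intermediate
5 | 2,5-dibromoanisole (1,4-dibromo-2-methoxybenzene) | COc1cc(Br)ccc1Br | starting material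
6 | (3,6-dibromo-2-methoxyphenyl)lithium | [Li]c1c(OC)c(Br)ccc1Br | intermediate
7 | lithium (3,6-dibromo-2-methoxyphenyl)tri(propan-2-yloxy)borate | [Li+].CC(C)O[B-](OC(C)C)(OC(C)C)c1c(OC)c(Br)ccc1Br | intermediate
8 | 3,6-dibromo-2-methoxyphenol | COc1c(O)c(Br)ccc1Br | intermediate
9 | potassium 3,6-dibromo-2-methoxyphenolate | COc1c([O-])c(Br)ccc1Br.[K+] | intermediate
10 | (3,6-dibromo-2-methoxyphenoxy)bis(3,5-dibromo-2-methoxyphenyl)-λ3-iodane | COc1c(Br)ccc(Br)c1OI(c1cc(Br)cc(Br)c1OC)c1cc(Br)cc(Br)c1OC | intermediate
11 | 1,4-dibromo-2-(3,5-dibromo-2-methoxyphenoxy)-3-methoxybenzene | COc1c(Br)ccc(Br)c1Oc1cc(Br)cc(Br)c1OC | intermediate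
12 | bis(O-dibromoboryl) ester of the target diphenol | BrB(Br)Oc1c(Br)cc(Br)cc1Oc1c(Br)ccc(Br)c1OB(Br)Br | intermediate
13 | 3,6-dibromo-2-(3,5-dibromo-2-hydroxyphenoxy)phenol (CNP0181200.0) | Oc1c(Br)cc(Br)cc1Oc1c(Br)ccc(Br)c1O | target

## Step count and risks

Total steps: 4. Longest linear sequence: 3 steps (1 → 4 → 11 → 13, or equally 5 → 8 → 11 → 13).

**Most likely to fail, with fallbacks:**

Step 1 (one-pot symmetric iodonium salt from a hindered, moderately deactivated anisole; oxidative side reactions or a stalled second arylation are possible). The fallback sets out from 1 and comes back at 11. Compound 1 is iodinated on its own (NIS, TFA, MeCN, rt) and aryl iodide 2 is isolated. Compound 2 is oxidised with mCPBA and TsOH·H2O in MeCN at 60 °C to (3,5-dibromo-2-methoxyphenyl)(hydroxy)(tosyloxy)-λ3-iodane F1. F1 is trapped in the same pot with 1,3,5-trimethoxybenzene to give the unsymmetrical (3,5-dibromo-2-methoxyphenyl)(2,4,6-trimethoxyphenyl)iodonium 4-methylbenzenesulfonate F2. F2 replaces 4 in the arylation of phenoxide 9; the electron-rich trimethoxyphenyl group stays on iodine as a non-transferable ligand, so only the dibromomethoxyphenyl group is delivered and 11 results.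

Step 3 (ligand coupling between a 2,6-disubstituted phenoxide and an ortho-substituted aryl group; steric retardation or aryne-derived regioisomers are possible). The fallback sets out from 8 and comes back at 11. Phenol 8 is coupled with the isolated aryl iodide 2 (made from 1 with NIS and TFA as above) in a ligand-accelerated Ullmann ether synthesis: CuI (10 mol %), picolinic acid (20 mol %), K3PO4, DMSO, 80–90 °C. The C–I bond reacts well ahead of the C–Br bonds at this temperature. This replaces the hypervalent-iodine arylation by a copper-catalysed cross-coupling; new compounds on this path: none F0.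

Step 2 (regioselective lithiation next to bromine; aryne formation, halogen dance or metalation at H3 or H4 are possible). The fallback sets out from 5 and comes back at 8, using no organolithium. Compound 5 is demethylated (BBr3, CH2Cl2) to 2,5-dibromophenol F3. F3 is ortho-formylated at its only free ortho position (MgCl2, Et3N, paraformaldehyde, MeCN, reflux) to 3,6-dibromo-2-hydroxybenzaldehyde F4. Dakin oxidation (H2O2, aqueous NaOH) gives 3,6-dibromobenzene-1,2-diol F5. Because F5 is symmetric, mono-methylation (MeI 1.0 equiv, K2CO3, acetone) can give only one mono-ether, 8, which is separated from the dimethyl ether and recovered F5.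

## Further compounds

F1 | step 1 | (3,5-dibromo-2-methoxyphenyl)(hydroxy)(tosyloxy)-λ3-iodane | COc1c(Br)cc(Br)cc1I(O)OS(=O)(=O)c1ccc(C)cc1
F2 | step 1 | (3,5-dibromo-2-methoxyphenyl)(2,4,6-trimethoxyphenyl)iodonium 4-methylbenzenesulfonate | COc1cc(OC)c([I+]c2cc(Br)cc(Br)c2OC)c(OC)c1.Cc1ccc(S(=O)(=O)[O-])cc1
F3 | step 2 | 2,5-dibromophenol | Oc1cc(Br)ccc1Br
F4 | step 2 | 3,6-dibromo-2-hydroxybenzaldehyde | O=Cc1c(O)c(Br)ccc1Br
F5 | step 2 | 3,6-dibromobenzene-1,2-diol | Oc1c(O)c(Br)ccc1Br
F0 | step 3 | none | none
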